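The route rests on the CH(OH)–CH(CH3)–CH2–CH(OH) segment of the eleven-membered ring, whose 1,4-dioxygenation is that of a 2-alkoxy-4-methyloxolane. The bond between the methyl-bearing carbon and the adjacent CH2 is made by a 5-exo radical cyclization of a bromoacetal tethered to a vinyl carbinol. In one operation this closes a temporary oxolane, converts the vinyl group into the methyl group with its configuration set relative to the carbinol carbon, and installs the second oxygenated carbon as a masked aldehyde. The precursor is an acyclic mixed bromoacetal on a limonene scaffold; the hydrindane is later grown from the limonene ring and the macrocycle is closed by a Nozaki–Hiyama–Kishi reaction.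

Key step: step 3

Remark: the acetal carbon of the oxolane (later the aldehyde carbon) forms as both epimers and is carried as such; it is left undefined in the SMILES.
Remark: A = 4-[(2S,3R)-5-ethoxy-3-methyloxolan-2-yl]but-1-en-2-yl, i.e. CH2=C(–)CH2CH2–(oxolan-2-yl) with the 3-methyl group trans to the chain.
Remark: bicyclic intermediates use indene numbering (C1–C3 five-membered ring, C3a/C7a ring fusion, C4–C7 six-membered ring).

Step 1
Reactants: 1 (R)-(+)-limonene; 2 (R)-2-vinyloxirane
Product: 4 (3S)-5-[(1R)-4-methylcyclohex-3-en-1-yl]hexa-1,5-dien-3-ol, via allyllithium 3 (not isolated)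
Conditions: n-BuLi, TMEDA, hexane, 25 °C; then 2, THF, −78 to 0 °C; H2O
Reagents that add atoms: none
Why: Allylic lithiation of the isopropenyl methyl group gives the symmetrical 2-substituted allyllithium 3, which should open the vinyl epoxide by SN2 attack at its unsubstituted carbon (epoxide ring opening), so the oxygen-bearing stereocentre of 2 passes unchanged into 4.

Step 2
Reactants: 4 (3S)-5-[(1R)-4-methylcyclohex-3-en-1-yl]hexa-1,5-dien-3-ol; 5 ethyl vinyl ether
Product: 6 (3S)-3-(2-bromo-1-ethoxyethoxy)-5-[(1R)-4-methylcyclohex-3-en-1-yl]hexa-1,5-diene (both acetal epimers)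
Conditions: N-bromosuccinimide, CH2Cl2, −40 to 0 °C
Reagents that add atoms: N-bromosuccinimide, O=C1CCC(=O)N1Br
Why: Bromoetherification (haloacetalization): the electron-rich enol ether is brominated far faster than the other alkenes and the secondary alcohol captures the oxocarbenium ion to give the mixed bromoacetal.

Step 3
Reactants: 6 (3S)-3-(2-bromo-1-ethoxyethoxy)-5-[(1R)-4-methylcyclohex-3-en-1-yl]hexa-1,5-diene
Product: 7 (4R,5S)-2-ethoxy-4-methyl-5-{3-[(1R)-4-methylcyclohex-3-en-1-yl]but-3-en-1-yl}oxolane (both C2 epimers)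
Conditions: Bu3SnH, AIBN (cat.), benzene, 80 °C, 0.02 M
Reagents that add atoms: none
Why: Bu3Sn• abstracts bromine from 6, the primary radical next to the acetal carbon adds to the internal vinyl carbon, and the new primary radical takes hydrogen from Bu3SnH to become the methyl group (radical chain). The closest known reaction is the Ueno–Stork haloacetal cyclization. The oxolane closes in the 5-exo-trig mode. The new methyl-bearing stereocentre is controlled by the existing carbinol centre: in the chair-like Beckwith–Houk transition state its CH2 substituent sits pseudo-equatorial, which places the methyl group trans to it on the ring (anti to oxygen in the open chain). The step needs 5-exo over 6-endo closure and cyclization faster than direct reduction; the three-atom O–CH(OEt) tether secures the first and a low stationary Bu3SnH concentration the second, while the remote ring and 1,1-disubstituted alkenes cannot compete.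

Step 4
Reactants: 7 (4R,5S)-2-ethoxy-4-methyl-5-{3-[(1R)-4-methylcyclohex-3-en-1-yl]but-3-en-1-yl}oxolane
Product: 9 (3R)-3-A-6-oxoheptanal, via ozonide 8 (not isolated)
Conditions: O3 (1 equiv, Sudan Red 7B end point), CH2Cl2, −78 °C; PPh3, −78 to 20 °C
Reagents that add atoms: ozone, [O-][O+]=O
Why: Ozonolysis: the trisubstituted ring alkene is much more electron-rich than the 1,1-disubstituted alkene and should be cleaved selectively with one equivalent of ozone, the ozonide being reduced by PPh3.

Step 5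
Reactants: 9 (3R)-3-A-6-oxoheptanal
Product: 10 (5S)-5-A-2-methylcyclopent-1-ene-1-carbaldehyde
Conditions: piperidine, AcOH, benzene, 80 °C, Dean–Stark
Reagents that add atoms: none
Why: Intramolecular aldol condensation through the piperidine enamine of the aldehyde, which attacks the methyl ketone and dehydrates to the conjugated enal; the stereocentre is not α to a carbonyl group and is untouched.

Step 6
Reactants: 10 (5S)-5-A-2-methylcyclopent-1-ene-1-carbaldehyde; 11 phenyl vinyl sulfone
Product: 14 5-(phenylsulfonyl)-3-A-2,3,4,5,6,7-hexahydro-1H-inden-4-ol (mixture at C4 and C5), via silyl dienol ether 12 (not isolated), via silylated cycloadduct 13 (not isolated)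
Conditions: TBSOTf, Et3N, CH2Cl2, −78 °C; then 11, toluene, 90 °C; then Bu4NF, THF, 0 °C
Reagents that add atoms: none
Why: γ-Enolization at the methyl group syn to the formyl group gives the s-cis-locked 1-silyloxy diene 12, which undergoes Diels–Alder cycloaddition with the vinyl sulfone (sulfonyl carbon next to the oxygenated carbon) before fluoride removes the silyl group; both new stereocentres are erased in steps 7 and 8.

Step 7
Reactants: 14 5-(phenylsulfonyl)-3-A-2,3,4,5,6,7-hexahydro-1H-inden-4-ol
Product: 15 5-(phenylsulfonyl)-3-A-1,2,3,5,6,7-hexahydro-4H-inden-4-one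
Conditions: Dess–Martin periodinane, NaHCO3, CH2Cl2, 20 °C
Reagents that add atoms: none
Why: Dess–Martin oxidation of the secondary allylic alcohol to the ketone under buffered conditions that spare the acetal.

Step 8
Reactants: 15 5-(phenylsulfonyl)-3-A-1,2,3,5,6,7-hexahydro-4H-inden-4-one
Product: 16 (3S)-3-A-1,2,3,5,6,7-hexahydro-4H-inden-4-one
Conditions: SmI2, THF/MeOH, −78 °C
Reagents that add atoms: none
Why: Reductive desulfonylation: electron transfer from SmI2 to the α-sulfonyl ketone cleaves the C–S bond and protonation of the samarium enolate leaves the enone with the tetrasubstituted ring-fusion double bond.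

Step 9
Reactants: 16 (3S)-3-A-1,2,3,5,6,7-hexahydro-4H-inden-4-one
Product: 17 (3R,3aR,7aS)-7a-methyl-3-A-octahydro-4H-inden-4-one (cis-fused)
Conditions: Me2CuLi (from MeLi and CuI), Et2O, −40 to 0 °C; H2O
Reagents that add atoms: lithium dimethylcuprate, [Li+].C[Cu-]C
Why: Organocuprate conjugate addition at the ring-fusion β-carbon, anti to side chain A on the neighbouring ring carbon, sets the quaternary centre, and protonation of the enolate from the same face gives the cis-fused hydrindanone with 3-H, 3a-H and 7a-CH3 on one face.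

Step 10
Reactants: 17 (3R,3aR,7aS)-7a-methyl-3-A-octahydro-4H-inden-4-one
Product: 19 7a-methyl-3-A-1,2,3,3a,7,7a-hexahydro-4H-inden-4-one (C5=C6), via lithium enolate 18 (not isolated)
Conditions: LiN(iPr)2, THF, −78 °C; then N-tert-butylbenzenesulfinimidoyl chloride, −78 °C
Reagents that add atoms: none
Why: Mukaiyama dehydrogenation: kinetic deprotonation at the less hindered α-CH2 gives enolate 18, which is sulfenylated at carbon and loses the sulfenamide by syn-elimination to give the enone without epimerizing the ring fusion.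

Step 11
Reactants: 19 7a-methyl-3-A-1,2,3,3a,7,7a-hexahydro-4H-inden-4-one
Product: 20 4,7a-dimethyl-3-A-2,3,3a,4,7,7a-hexahydro-1H-inden-4-ol (both C4 epimers)
Conditions: MeLi, Et2O/THF, −78 °C; H2O
Reagents that add atoms: methyllithium, [Li]C
Why: 1,2-Addition of the organolithium to the enone carbonyl gives the tertiary allylic alcohol, whose configuration is irrelevant because this carbon becomes sp2 in step 12.

Step 12
Reactants: 20 4,7a-dimethyl-3-A-2,3,3a,4,7,7a-hexahydro-1H-inden-4-ol
Product: 21 4,7a-dimethyl-3-A-1,2,3,3a,7,7a-hexahydro-6H-inden-6-one (C4=C5)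
Conditions: [C5H5NH][CrO3Cl], NaOAc, 4 Å molecular sieves, CH2Cl2, 20 °C
Reagents that add atoms: none
Why: Babler–Dauben oxidative transposition: the chromate ester of the tertiary allylic alcohol undergoes a [3,3] shift and is oxidized to the β-methyl enone, the acetate buffer protecting the acetal.

Step 13
Reactants: 21 4,7a-dimethyl-3-A-1,2,3,3a,7,7a-hexahydro-6H-inden-6-one
Product: 23 7-hydroxy-4,7a-dimethyl-3-A-1,2,3,3a,7,7a-hexahydro-6H-inden-6-one (7-OH cis to 7a-CH3), via potassium dienolate 22 (not isolated)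
Conditions: KN(SiMe3)2, THF, −78 °C; then 3-phenyl-2-(phenylsulfonyl)oxaziridine, −78 °C; H2O
Reagents that add atoms: 3-phenyl-2-(phenylsulfonyl)oxaziridine (Davis oxaziridine), O=S(=O)(c1ccccc1)N1OC1c1ccccc1
Why: Enolate oxidation: kinetic α′-deprotonation gives the cross-conjugated dienolate 22, which should be hydroxylated on the convex face of the cis-hydrindane (the face of the angular methyl group); the ketol centre is epimerizable and this pseudo-equatorial epimer is also expected to be the more stable one.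

Step 14
Reactants: 23 7-hydroxy-4,7a-dimethyl-3-A-1,2,3,3a,7,7a-hexahydro-6H-inden-6-one
Product: 24 7-hydroxy-5-iodo-4,7a-dimethyl-3-A-1,2,3,3a,7,7a-hexahydro-6H-inden-6-one
Conditions: I2, pyridine, DMAP (cat.), CH2Cl2, 20 °C
Reagents that add atoms: iodine, II
Why: α-Iodination of the enone by amine conjugate addition, iodination of the resulting enolate and elimination of the amine (Baylis–Hillman-type addition–elimination), under conditions that leave isolated alkenes alone.

Step 15
Reactants: 24 7-hydroxy-5-iodo-4,7a-dimethyl-3-A-1,2,3,3a,7,7a-hexahydro-6H-inden-6-one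
Product: 25 5-iodo-4,7a-dimethyl-3-A-2,3,3a,6,7,7a-hexahydro-1H-indene-6,7-diol (6-OH trans to 7-OH)
Conditions: NaBH4, CeCl3·7H2O, EtOH, −40 °C
Reagents that add atoms: none
Why: Luche 1,2-reduction of the iodoenone with hydride delivered on the convex face, anti to nothing but hydrogen and syn to the 7-hydroxyl group, which should give the trans-diol; ethanol as solvent makes any acetal exchange degenerate.

Step 16
Reactants: 25 5-iodo-4,7a-dimethyl-3-A-2,3,3a,6,7,7a-hexahydro-1H-indene-6,7-diol
Product: 26 5-iodo-4,7a-dimethyl-3-A-2,3,3a,6,7,7a-hexahydro-1H-indene-6,7-diyl diacetate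
Conditions: Ac2O, pyridine, DMAP (cat.), CH2Cl2, 20 °C
Reagents that add atoms: acetic anhydride, CC(=O)OC(C)=O
Why: DMAP-catalysed acylation of both secondary alcohols, the acetal still masking the other two oxygen functions.

Step 17
Reactants: 26 5-iodo-4,7a-dimethyl-3-A-2,3,3a,6,7,7a-hexahydro-1H-indene-6,7-diyl diacetate
Product: 27 lactol: 26 with 5-hydroxy in place of 5-ethoxy on the oxolane (both anomers)
Conditions: AcOH/THF/H2O (3:1:1), 40 °C
Reagents that add atoms: water, O
Why: Acid-catalysed hydrolysis of the mixed cyclic acetal to the hemiacetal, conditions under which the allylic acetates and the alkenyl iodide should persist.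

Step 18
Reactants: 27 lactol
Product: 28 target diol diacetate CNP0114864.2
Conditions: CrCl2 (excess), NiCl2 (cat.), DMSO/THF, 25 °C, 0.002 M
Reagents that add atoms: none
Why: Nozaki–Hiyama–Kishi reaction: zerovalent nickel inserts into the C–I bond, transmetalation gives the alkenylchromium species, and this adds to the aldehyde released from the lactol to close the eleven-membered ring, addition on the aldehyde face turned away from the ring interior being expected to give the (S)-carbinol.

Compound list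
1 | (R)-(+)-limonene, (4R)-1-methyl-4-(prop-1-en-2-yl)cyclohex-1-ene | CC1=CC[C@@H](CC1)C(C)=C | starting material
2 | (R)-2-vinyloxirane | C=C[C@@H]1CO1 | starting material
3 | {2-[(1R)-4-methylcyclohex-3-en-1-yl]prop-2-en-1-yl}lithium | [Li]CC(=C)[C@@H]1CCC(C)=CC1 | intermediate (not isolated)
4 | (3S)-5-[(1R)-4-methylcyclohex-3-en-1-yl]hexa-1,5-dien-3-ol | CC1=CC[C@@H](CC1)C(=C)CC[C@H](O)C=C | intermediate
5 | ethyl vinyl ether | C=COCC | starting material
6 | (3S)-3-(2-bromo-1-ethoxyethoxy)-5-[(1R)-4-methylcyclohex-3-en-1-yl]hexa-1,5-diene, both acetal epimers | CC1=CC[C@@H](CC1)C(=C)CC[C@H](OC(CBr)OCC)C=C | intermediate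
7 | (4R,5S)-2-ethoxy-4-methyl-5-{3-[(1R)-4-methylcyclohex-3-en-1-yl]but-3-en-1-yl}oxolane, 4-methyl trans to the 5-substituent | CC1=CC[C@@H](CC1)C(=C)CC[C@@H]2OC(OCC)C[C@H]2C | intermediate
8 | secondary ozonide (1,2,4-trioxolane) of the ring double bond of 7 | CC12CC[C@@H](C(=C)CC[C@@H]3OC(OCC)C[C@H]3C)CC(OO1)O2 | intermediate (not isolated)
9 | (3R)-3-A-6-oxoheptanal | CC(=O)CC[C@H](CC=O)C(=C)CC[C@@H]1OC(OCC)C[C@H]1C | intermediate
10 | (5S)-5-A-2-methylcyclopent-1-ene-1-carbaldehyde | CC1=C(C=O)[C@@H](CC1)C(=C)CC[C@@H]2OC(OCC)C[C@H]2C | intermediate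
11 | phenyl vinyl sulfone | C=CS(=O)(=O)c1ccccc1 | starting material
12 | 1-[(E)-(tert-butyldimethylsilyloxy)methylidene]-2-methylidene-5-A-cyclopentane (ring stereocentre as in 10) | C=C1CC[C@@H](C(=C)CC[C@@H]2OC(OCC)C[C@H]2C)/C1=C\O[Si](C)(C)C(C)(C)C | intermediate (not isolated)
13 | 4-(tert-butyldimethylsilyloxy)-5-(phenylsulfonyl)-3-A-2,3,4,5,6,7-hexahydro-1H-indene (mixture at C4 and C5) | CC(C)(C)[Si](C)(C)OC1C(CCC2=C1[C@H](C(=C)CC[C@@H]3OC(OCC)C[C@H]3C)CC2)S(=O)(=O)c1ccccc1 | intermediate (not isolated)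
14 | 5-(phenylsulfonyl)-3-A-2,3,4,5,6,7-hexahydro-1H-inden-4-ol (mixture at C4 and C5) | OC1C(CCC2=C1[C@H](C(=C)CC[C@@H]3OC(OCC)C[C@H]3C)CC2)S(=O)(=O)c1ccccc1 | intermediate
15 | 5-(phenylsulfonyl)-3-A-1,2,3,5,6,7-hexahydro-4H-inden-4-one (mixture at C5) | O=C1C(CCC2=C1[C@H](C(=C)CC[C@@H]3OC(OCC)C[C@H]3C)CC2)S(=O)(=O)c1ccccc1 | intermediate
16 | (3S)-3-A-1,2,3,5,6,7-hexahydro-4H-inden-4-one | O=C1CCCC2=C1[C@H](C(=C)CC[C@@H]3OC(OCC)C[C@H]3C)CC2 | intermediate
17 | (3R,3aR,7aS)-7a-methyl-3-A-octahydro-4H-inden-4-one, cis-fused, A trans to the 7a-methyl group | O=C1CCC[C@@]2(C)CC[C@@H](C(=C)CC[C@@H]3OC(OCC)C[C@H]3C)[C@@H]12 | intermediate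
18 | lithium enolate of 17 (C4–OLi, C4=C5) | [Li]OC1=CCC[C@@]2(C)CC[C@@H](C(=C)CC[C@@H]3OC(OCC)C[C@H]3C)[C@@H]12 | intermediate (not isolated)
19 | 7a-methyl-3-A-1,2,3,3a,7,7a-hexahydro-4H-inden-4-one (C5=C6, stereocentres as in 17) | O=C1C=CC[C@@]2(C)CC[C@@H](C(=C)CC[C@@H]3OC(OCC)C[C@H]3C)[C@@H]12 | intermediate
20 | 4,7a-dimethyl-3-A-2,3,3a,4,7,7a-hexahydro-1H-inden-4-ol (both C4 epimers) | CC1(O)C=CC[C@@]2(C)CC[C@@H](C(=C)CC[C@@H]3OC(OCC)C[C@H]3C)[C@@H]12 | intermediate
21 | 4,7a-dimethyl-3-A-1,2,3,3a,7,7a-hexahydro-6H-inden-6-one (C4=C5, stereocentres as in 17) | CC1=CC(=O)C[C@@]2(C)CC[C@@H](C(=C)CC[C@@H]3OC(OCC)C[C@H]3C)[C@@H]12 | intermediate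
22 | potassium dienolate of 21 (C6–OK, C6=C7) | CC1=CC(O[K])=C[C@@]2(C)CC[C@@H](C(=C)CC[C@@H]3OC(OCC)C[C@H]3C)[C@@H]12 | intermediate (not isolated)
23 | 7-hydroxy-4,7a-dimethyl-3-A-1,2,3,3a,7,7a-hexahydro-6H-inden-6-one, 7-OH cis to 7a-CH3 | CC1=CC(=O)[C@H](O)[C@@]2(C)CC[C@@H](C(=C)CC[C@@H]3OC(OCC)C[C@H]3C)[C@@H]12 | intermediate
24 | 7-hydroxy-5-iodo-4,7a-dimethyl-3-A-1,2,3,3a,7,7a-hexahydro-6H-inden-6-one | CC1=C(I)C(=O)[C@H](O)[C@@]2(C)CC[C@@H](C(=C)CC[C@@H]3OC(OCC)C[C@H]3C)[C@@H]12 | intermediate
25 | 5-iodo-4,7a-dimethyl-3-A-2,3,3a,6,7,7a-hexahydro-1H-indene-6,7-diol, 6-OH trans to 7-OH, 7-OH cis to 7a-CH3 | CC1=C(I)[C@@H](O)[C@H](O)[C@@]2(C)CC[C@@H](C(=C)CC[C@@H]3OC(OCC)C[C@H]3C)[C@@H]12 | intermediate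
26 | 6,7-diacetate of 25 | CC1=C(I)[C@@H](OC(C)=O)[C@H](OC(C)=O)[C@@]2(C)CC[C@@H](C(=C)CC[C@@H]3OC(OCC)C[C@H]3C)[C@@H]12 | intermediate
27 | lactol: 26 with 5-hydroxy in place of 5-ethoxy on the oxolane (both anomers) | CC1=C(I)[C@@H](OC(C)=O)[C@H](OC(C)=O)[C@@]2(C)CC[C@@H](C(=C)CC[C@@H]3OC(O)C[C@H]3C)[C@@H]12 | intermediate
28 | CNP0114864.2, the tricyclic diol diacetate | C=C1CC[C@H](O)[C@H](C)C[C@H](O)C2=C(C)[C@@H]3[C@H]1CC[C@]3(C)[C@@H](OC(C)=O)[C@@H]2OC(C)=O | target

Total step count: 18. Longest linear sequence: 18 steps (from 1).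

Steps most likely to fail

Step 18. The lactol may release the hydroxy aldehyde too slowly, so that the alkenylchromium species is protonated or the chain oligomerizes, and the new carbinol may form with poor facial selectivity. The fallback sets out from 27 and comes back at 28. Lactol 27 is reduced with NaBH4 in EtOH to the open-chain 1,4-diol F1, both hydroxyl groups are silylated (Et3SiCl, imidazole) to the bis(triethylsilyl) ether F2, and Swern oxidation converts the primary silyl ether selectively into the free aldehyde F3. Nozaki–Hiyama–Kishi closure (CrCl2, NiCl2, DMSO) then gives the macrocyclic silyl ether F4. If the carbinol forms mainly with the wrong configuration, F4 is oxidized with MnO2 to the macrocyclic enone F5 and reduced under reagent control (Corey–Bakshi–Shibata reduction) back to F4. HF·pyridine removes the silyl group and gives 28.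

Step 13. Facial selectivity in the enolate oxidation may be poor, giving the epimeric ketol.

Step 1. Regioselectivity in the epoxide opening may be lost through attack at the allylic carbon or at the vinyl terminus. The fallback sets out from 3 and comes back at 4. Allyllithium 3 is added to (S)-epichlorohydrin (ClC[C@@H]1CO1) with BF3·OEt2 at −78 °C, which opens the epoxide at its CH2 group and gives the chlorohydrin F6. NaOH closes it to the terminal epoxide F7 with the carbinol configuration retained. Excess dimethylsulfonium methylide (Me3SI, n-BuLi) opens F7 at its terminal carbon and the betaine loses dimethyl sulfide, giving the allylic alcohol 4.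

Further compounds
F1 | step 18 | 1,4-diol: 26 with the side chain CH2=C(–)CH2CH2CH(OH)CH(CH3)CH2CH2OH in place of A | CC1=C(I)[C@@H](OC(C)=O)[C@H](OC(C)=O)[C@@]2(C)CC[C@@H](C(=C)CC[C@H](O)[C@H](C)CCO)[C@@H]12
F2 | step 18 | bis(triethylsilyl) ether of F1 | CC1=C(I)[C@@H](OC(C)=O)[C@H](OC(C)=O)[C@@]2(C)CC[C@@H](C(=C)CC[C@H](O[Si](CC)(CC)CC)[C@H](C)CCO[Si](CC)(CC)CC)[C@@H]12
F3 | step 18 | aldehyde: F2 with CHO in place of the primary CH2OSiEt3 | CC1=C(I)[C@@H](OC(C)=O)[C@H](OC(C)=O)[C@@]2(C)CC[C@@H](C(=C)CC[C@H](O[Si](CC)(CC)CC)[C@H](C)CC=O)[C@@H]12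
F4 | step 18 | macrocyclic silyl ether: 28 with OSiEt3 on the carbinol carbon next to the methyl-bearing carbon | C=C1CC[C@H](O[Si](CC)(CC)CC)[C@H](C)C[C@H](O)C2=C(C)[C@@H]3[C@H]1CC[C@]3(C)[C@@H](OC(C)=O)[C@@H]2OC(C)=O
F5 | step 18 | macrocyclic enone: F4 with C=O in place of the allylic CH(OH) | C=C1CC[C@H](O[Si](CC)(CC)CC)[C@H](C)CC(=O)C2=C(C)[C@@H]3[C@H]1CC[C@]3(C)[C@@H](OC(C)=O)[C@@H]2OC(C)=O
F6 | step 1 | (2S)-1-chloro-5-[(1R)-4-methylcyclohex-3-en-1-yl]hex-5-en-2-ol | CC1=CC[C@@H](CC1)C(=C)CC[C@H](O)CCl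
F7 | step 1 | (2S)-2-{3-[(1R)-4-methylcyclohex-3-en-1-yl]but-3-en-1-yl}oxirane | CC1=CC[C@@H](CC1)C(=C)CC[C@H]1CO1
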